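The left-handed product of the midnight run reached 38.6 % after 90.0 s, out of the 50 % that the left-handed substrate can give. So I reckoned with f, the fraction of that substrate left, c(left-handed substrate) over its charge, and with a pseudo-first-order constant for this kinetic resolution:

k = −ln(f)/t

first reading: k = 0.0140 s⁻¹
last reading: k = 0.0164 s⁻¹

- midnight: left-handed substrate 0.75 M; right-handed substrate 0.75 M; solid reagent 3 equiv; catalyst 2.5 mol%; added ligand 31 mM; run made earlier
- flask: left-handed substrate 0.75 M; solid reagent 3.00 equiv; catalyst 5 mol%; added ligand 31 mM; right-handed substrate 0.75 M

- midnight (time / s: left-handed product / %): 15.0: 9.5; 30.0: 18.6; 50.0: 26.8; 60.0: 30.1; 80.0: 36.1; 90.0: 38.6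

(each reading ± 0.3 percentage points)

1. apparent order in catalyst when 30 % of the left-handed substrate and right-handed substrate together are converted (percent change of the rate of making left-handed product for one percent more catalyst charged)
2. factor on the rate of making left-handed product when 30 % of the left-handed substrate and right-handed substrate together are converted if catalyst is charged twice over

The constant read higher at the end than at the start, and I took this as the solid reagent's dissolving, a step I assumed to need no catalyst, holding back the early rate. For two steps in series, one independent of catalyst and the other first order in it, the order in catalyst equals the observed rate over the rate the catalytic step could give. I therefore folded the midnight run into one number, the early constant over the late one, with the late constant standing in for the catalytic step: my estimate of the share of the rate that answers to catalyst: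

n = 0.855

I committed to an order of n and, taking two to the power n, a doubling factor of 1.81.

One number was not quite enough. Added ligand per catalyst is 1.65 in the midnight run but 0.827 in the flask, and n, read from the first and last readings of the midnight run, carries neither that change nor the flask's loading of 5 mol%, so the order in the flask may lie on either side of n.

The forecast gave 0.8 (0.45 to 1.2) and 1.7 (1.3 to 2.4): “The data cannot test that, so the ranges are wide.”

The flask gave an order of 0.95 and a factor of 1.81.

    coupling partner + catalyst + left-handed substrate → catalyst + left-handed product (k = 7.21 M⁻² s⁻¹)
    catalyst + added ligand ⇌ idle complex, settled at all times (K = 41.0 M⁻¹)
    solid reagent ⇌ coupling partner, rate k3*(cs3 - [coupling partner]) while solid is left; crystals form when [coupling partner] > cs3 (solubility = 0.260 M, k = 0.464 s⁻¹)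
    coupling partner + catalyst + right-handed substrate → catalyst + right-handed product (k = 3.90 M⁻² s⁻¹)

Two to the power n gives 1.81 against that factor, while the local order stands above n, at 1.11 times it. In the flask at 0.500 min, free catalyst stood at 60.2 % of the charge and idle complex at 39.8 %.

The earlier runs and the new flask stem from a simulated flask for substances that don't exist, and the scatter is random.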